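**Retrosynthetic overview**
1. Target 30 is cut at the C3–O ester bond into the trienone alcohol 22 and (2E,4E,6S)-6-methylocta-2,4-dienoic acid 28; 28 comes from (S)-2-methylbutan-1-ol 23 by oxidation, vinylogous HWE olefination and saponification.
2. 22 goes back to the diene silyl ether 15: the C7 isopropylidene by acetone aldol and dehydration, the C8 ketone by allylic oxidation of the only allylic CH2.
3. Feature carrying the strategy (eremophilane numbering): the heteroannular diene C9=C10–C1=C2 runs through ring B (C5–C6–C7–C8–C9–C10) and ring A (C1–C2–C3–C4–C5–C10), with C10 at the fusion beside the quaternary C5. This is the footprint of an enyne metathesis cascade on a C10≡C1 alkyne held by C5, so 15 is cut at C9=C10 and C1=C2 to the acyclic dienyne 14.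
4. 14 goes back to butenolide 1: alkyne from the lactone carbonyl (lactol, Ohira–Bestmann), C5 by two enolate alkylations, C4 by anti cuprate addition, C3 from the chiral pool, vinyl from the CH2OH arm.
5. Ring order: ring B first, ring A second, both in the one operation of step 11; before it the only ring is the lactone template, opened in step 6.

Key step: step 11

Assumption: the R butenolide 1 (the less common enantiomer, D-glutamic acid series) is bought as the single enantiomer; the target requires R, and all three ring stereocenters derive from its C5.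

**Route**

Step 1
Reactants: 1 (R)-5-(hydroxymethyl)furan-2(5H)-one
Product: 2 (R)-5-{[(tert-butyldimethylsilyl)oxy]methyl}furan-2(5H)-one
Conditions: TBSCl, imidazole, DMF, 0 °C → rt
Reagents that add atoms: tert-butyldimethylsilyl chloride, CC(C)(C)[Si](C)(C)Cl
Why: Imidazole-promoted silylation of the primary alcohol is a standard protection, and the weakly basic medium does not enolize the butenolide toward the 2-oxyfuran, so the C5 stereocenter is kept.

Step 2
Reactants: 2 (R)-5-{[(tert-butyldimethylsilyl)oxy]methyl}furan-2(5H)-one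
Product: 3 (4R,5R)-5-{[(tert-butyldimethylsilyl)oxy]methyl}-4-methyldihydrofuran-2(3H)-one
Conditions: Me2CuLi (from MeLi and CuI), Et2O, −78 → −30 °C; aq NH4Cl
Reagents that add atoms: lithium dimethylcuprate, [Li+].C[Cu-]C (made in the flask from methyllithium, [Li]C, and CuI)
Why: Conjugate addition of a Gilman cuprate to the butenolide delivers the methyl group to C4 on the face opposite the C5 CH2OTBS group, which sets the 4,5-trans relationship (C4 of the eremophilane) under substrate control.

Step 3
Reactants: 3 (4R,5R)-5-{[(tert-butyldimethylsilyl)oxy]methyl}-4-methyldihydrofuran-2(3H)-one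
Product: 5 (3R,4R,5R)-5-{[(tert-butyldimethylsilyl)oxy]methyl}-3,4-dimethyldihydrofuran-2(3H)-one, via lithium enolate 4 (not isolated)
Conditions: LiN(i-Pr)2, THF, −78 °C; MeI, −78 → −40 °C
Reagents that add atoms: iodomethane, CI
Why: Alkylation of the lithium lactone enolate with iodomethane should give mainly the 3,4-trans isomer, but the C3 configuration is of no consequence because this carbon is made planar again in step 4.

Step 4
Reactants: 5 (3R,4R,5R)-5-{[(tert-butyldimethylsilyl)oxy]methyl}-3,4-dimethyldihydrofuran-2(3H)-one; 6 pent-4-enyl bromide (5-bromopent-1-ene)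
Product: 8 (3R,4R,5R)-5-{[(tert-butyldimethylsilyl)oxy]methyl}-3,4-dimethyl-3-(pent-4-en-1-yl)dihydrofuran-2(3H)-one, via lithium enolate 7 (not isolated)
Conditions: LiN(i-Pr)2, THF, −78 °C; 6, DMPU, −78 → 0 °C
Reagents that add atoms: none
Why: SN2 alkylation of the tetrasubstituted lithium enolate, in which the pentenyl group should enter on the face opposite the adjacent C4 methyl group (1,2-induction, expected to outweigh the 1,3-effect of the C5 side chain), leaving the two methyl groups cis and setting the quaternary center (C5 of the eremophilane).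

Step 5
Reactants: 8 (3R,4R,5R)-5-{[(tert-butyldimethylsilyl)oxy]methyl}-3,4-dimethyl-3-(pent-4-en-1-yl)dihydrofuran-2(3H)-one
Product: 9 (3R,4R,5R)-5-{[(tert-butyldimethylsilyl)oxy]methyl}-3,4-dimethyl-3-(pent-4-en-1-yl)tetrahydrofuran-2-ol (lactol, both anomers)
Conditions: i-Bu2AlH, CH2Cl2, −78 °C; aq KNaC4H4O6 (potassium sodium tartrate)
Reagents that add atoms: none
Why: Half-reduction of the lactone by i-Bu2AlH at −78 °C stops at the tetrahedral aluminium alkoxide, helped by the neighbouring quaternary carbon, and gives the lactol without touching the silyl ether or the alkene.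

Step 6
Reactants: 9 lactol (3R,4R,5R)-5-{[(tert-butyldimethylsilyl)oxy]methyl}-3,4-dimethyl-3-(pent-4-en-1-yl)tetrahydrofuran-2-ol
Product: 10 (2R,3R,4R)-1-[(tert-butyldimethylsilyl)oxy]-4-ethynyl-3,4-dimethylnon-8-en-2-ol
Conditions: dimethyl (1-diazo-2-oxopropyl)phosphonate, K2CO3, MeOH, 0 °C → rt
Reagents that add atoms: dimethyl (1-diazo-2-oxopropyl)phosphonate, CC(=O)C(=[N+]=[N-])P(=O)(OC)OC
Why: Ohira–Bestmann (Seyferth–Gilbert) homologation acts on the open hydroxy aldehyde form of the lactol, the aldehyde carbon has no α-hydrogen so nothing can epimerize, and the 1,2-hydrogen shift of the alkylidene carbene gives the terminal alkyne with the C2 hydroxyl set free.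

Step 7
Reactants: 10 (2R,3R,4R)-1-[(tert-butyldimethylsilyl)oxy]-4-ethynyl-3,4-dimethylnon-8-en-2-ol
Product: 11 (2R,3R,4R)-1,2-bis[(tert-butyldimethylsilyl)oxy]-4-ethynyl-3,4-dimethylnon-8-ene
Conditions: TBSOTf, 2,6-lutidine, CH2Cl2, −78 → 0 °C
Reagents that add atoms: tert-butyldimethylsilyl trifluoromethanesulfonate, CC(C)(C)[Si](C)(C)OS(=O)(=O)C(F)(F)F
Why: Silylation of the hindered secondary alcohol with the silyl triflate and a hindered pyridine base is reliable, and because both oxygens end up with the same silyl group any 1,2-silyl migration during step 6 is of no consequence.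

Step 8
Reactants: 11 (2R,3R,4R)-1,2-bis[(tert-butyldimethylsilyl)oxy]-4-ethynyl-3,4-dimethylnon-8-ene
Product: 12 (2R,3R,4R)-2-[(tert-butyldimethylsilyl)oxy]-4-ethynyl-3,4-dimethylnon-8-en-1-ol
Conditions: HF·pyridine, pyridine, THF, 0 °C
Reagents that add atoms: none
Why: Buffered HF·pyridine cleaves the primary TBS ether much faster than the secondary one, which is shielded by the branched C3 and the quaternary C4.

Step 9
Reactants: 12 (2R,3R,4R)-2-[(tert-butyldimethylsilyl)oxy]-4-ethynyl-3,4-dimethylnon-8-en-1-ol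
Product: 13 (2R,3R,4R)-2-[(tert-butyldimethylsilyl)oxy]-4-ethynyl-3,4-dimethylnon-8-enal
Conditions: Dess–Martin periodinane, CH2Cl2, 0 °C → rt
Reagents that add atoms: none
Why: Dess–Martin oxidation runs under near-neutral conditions, so the α-silyloxy aldehyde should form without epimerization at C2 and without affecting the alkyne or the alkene.

Step 10
Reactants: 13 (2R,3R,4R)-2-[(tert-butyldimethylsilyl)oxy]-4-ethynyl-3,4-dimethylnon-8-enal
Product: 14 (3S,4R,5R)-3-[(tert-butyldimethylsilyl)oxy]-5-ethynyl-4,5-dimethyldeca-1,9-diene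
Conditions: Ph3PCH3Br, KN(SiMe3)2, THF, 0 °C; then 13, −78 → 0 °C
Reagents that add atoms: methyltriphenylphosphonium bromide, C[P+](c1ccccc1)(c1ccccc1)c1ccccc1.[Br-]
Why: Wittig methylenation with the non-stabilized ylide at low temperature adds to the aldehyde faster than it can enolize it, so the α-silyloxy stereocenter should survive while the vinyl group of the metathesis precursor is installed.

Step 11
Reactants: 14 (3S,4R,5R)-3-[(tert-butyldimethylsilyl)oxy]-5-ethynyl-4,5-dimethyldeca-1,9-diene
Product: 15 tert-butyl{[(1R,2S,8aR)-1,8a-dimethyl-1,2,6,7,8,8a-hexahydronaphthalen-2-yl]oxy}dimethylsilane (eremophila-1,9-dien-3-ol TBS ether)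
Conditions: second-generation Grubbs catalyst (H2IMes)(PCy3)Cl2Ru=CHPh (10 mol %), toluene (0.005 M), 60 °C, argon
Reagents that add atoms: none
Why: The ruthenium benzylidene exchanges onto the unhindered terminal alkene of the pentenyl arm (C9); this alkylidene undergoes [2+2] cycloaddition with the C10≡C1 alkyne and cycloreversion to give the C9=C10 bond and a ruthenium vinylcarbene at C1, which then undergoes ring-closing olefin metathesis with the C3 vinyl group to form C1=C2 and release ethylene. The closest known reaction type is the tandem ring-closing enyne metathesis (dienyne cascade) that turns acyclic dienynes into fused bicyclic 1,3-dienes. Ring B closes in the six-exo enyne mode (C9 onto the inner alkyne carbon C10, ring C5–C6–C7–C8–C9–C10), and ring A closes by six-membered ring-closing metathesis of the C1 carbene with the C2 alkene (ring C1–C2–C3–C4–C5–C10); both rings must share the C5–C10 bond because both arms hang from C5. No stereocenter is formed, and C3, C4 and C5 are sp3 spectators that cannot epimerize under these neutral conditions. The step needs site selectivity for loading at C9 and not at C2, since a C2 alkylidene closing exo onto C10 would give a cyclopentene. This is secured by the allylic OTBS group and the C4 branch, which make the C2 vinyl group a slow-loading alkene, while high dilution suppresses intermolecular metathesis.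

Step 12
Reactants: 15 tert-butyl{[(1R,2S,8aR)-1,8a-dimethyl-1,2,6,7,8,8a-hexahydronaphthalen-2-yl]oxy}dimethylsilane
Product: 16 (4aR,5R,6S)-6-[(tert-butyldimethylsilyl)oxy]-4a,5-dimethyl-4,4a,5,6-tetrahydronaphthalen-2(3H)-one (1,9-dien-8-one)
Conditions: CrO3, 3,5-dimethylpyrazole, CH2Cl2, −20 °C
Reagents that add atoms: chromium trioxide, O=[Cr](=O)=O
Why: Allylic oxidation with the CrO3–3,5-dimethylpyrazole complex should convert the only allylic methylene (C8) into the ketone, as in the known oxidation of steroidal 3,5-dienes to 3,5-dien-7-ones, while the other allylic C–H (C3) is tertiary and screened by the OTBS group and the C4 methyl group.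

Step 13
Reactants: 16 (4aR,5R,6S)-6-[(tert-butyldimethylsilyl)oxy]-4a,5-dimethyl-4,4a,5,6-tetrahydronaphthalen-2(3H)-one
Product: 19 (4aR,5R,6S)-6-[(tert-butyldimethylsilyl)oxy]-3-(2-hydroxypropan-2-yl)-4a,5-dimethyl-4,4a,5,6-tetrahydronaphthalen-2(3H)-one (both C3 epimers), via lithium enolate 17 (not isolated), via chlorozinc enolate 18 (not isolated)
Conditions: LiN(i-Pr)2, THF, −78 °C; ZnCl2; acetone, −78 → −40 °C; aq NH4Cl
Reagents that add atoms: acetone, CC(C)=O
Why: Kinetic deprotonation of the dienone by the lithium amide takes place at the α' methylene C7 (cross-conjugated enolate), and the derived zinc enolate should add to acetone in an aldol reaction without retro-aldol or proton transfer; the new C7 stereocenter is not controlled and is removed in step 14.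

Step 14
Reactants: 19 (4aR,5R,6S)-6-[(tert-butyldimethylsilyl)oxy]-3-(2-hydroxypropan-2-yl)-4a,5-dimethyl-4,4a,5,6-tetrahydronaphthalen-2(3H)-one
Product: 21 (4aR,5R,6S)-6-[(tert-butyldimethylsilyl)oxy]-4a,5-dimethyl-3-(propan-2-ylidene)-4,4a,5,6-tetrahydronaphthalen-2(3H)-one, via tertiary mesylate 20 (not isolated)
Conditions: MsCl, Et3N, CH2Cl2, 0 °C → rt; then DBU, rt
Reagents that add atoms: none
Why: Mesylation of the tertiary alcohol through sulfene followed by E1cB elimination of the acidic C7 hydrogen with DBU should give the conjugated tetrasubstituted isopropylidene and not the isopropenyl isomer.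

Step 15
Reactants: 21 (4aR,5R,6S)-6-[(tert-butyldimethylsilyl)oxy]-4a,5-dimethyl-3-(propan-2-ylidene)-4,4a,5,6-tetrahydronaphthalen-2(3H)-one
Product: 22 (4aR,5R,6S)-6-hydroxy-4a,5-dimethyl-3-(propan-2-ylidene)-4,4a,5,6-tetrahydronaphthalen-2(3H)-one
Conditions: HF·pyridine, THF, 0 °C → rt
Reagents that add atoms: none
Why: Cleavage of the silyl ether with HF·pyridine is non-basic, so the trienone is not enolized toward C3 and the carbinol configuration is kept.

Step 16
Reactants: 23 (S)-2-methylbutan-1-ol
Product: 24 (S)-2-methylbutanal (used at once as a dried CH2Cl2 solution)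
Conditions: TEMPO (cat.), KBr (cat.), NaOCl, NaHCO3, CH2Cl2/H2O, 0 °C
Reagents that add atoms: none
Why: TEMPO-catalysed hypochlorite oxidation (Anelli conditions) in a buffered two-phase system stops at the aldehyde and is fast enough at 0 °C to keep the α-stereocenter.

Step 17
Reactants: 24 (S)-2-methylbutanal; 25 triethyl 4-phosphonocrotonate, ethyl (E)-4-(diethoxyphosphoryl)but-2-enoate
Product: 27 ethyl (2E,4E,6S)-6-methylocta-2,4-dienoate, via lithiated phosphonate 26 (not isolated)
Conditions: 25, LiN(SiMe3)2, THF, −78 °C; then 24, −78 → 0 °C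
Reagents that add atoms: none
Why: Vinylogous Horner–Wadsworth–Emmons olefination through the γ-carbon of the stabilized phosphonate anion should form the new C4=C5 alkene with E geometry and keep the 2E alkene, and at −78 °C with no excess base the aldehyde stereocenter is not epimerized.

Step 18
Reactants: 27 ethyl (2E,4E,6S)-6-methylocta-2,4-dienoate
Product: 28 (2E,4E,6S)-6-methylocta-2,4-dienoic acid
Conditions: LiOH, THF/MeOH/H2O, rt; then aq HCl
Reagents that add atoms: lithium hydroxide, [Li+].[OH-]
Why: Saponification of the ethyl ester by hydroxide (acyl–oxygen cleavage) and acidification gives the acid, and the remote C6 hydrogen is not acidic enough to be removed under these conditions.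

Step 19
Reactants: 22 (4aR,5R,6S)-6-hydroxy-4a,5-dimethyl-3-(propan-2-ylidene)-4,4a,5,6-tetrahydronaphthalen-2(3H)-one; 28 (2E,4E,6S)-6-methylocta-2,4-dienoic acid
Product: 30 (1R,2S,8aR)-1,8a-dimethyl-6-oxo-7-(propan-2-ylidene)-1,2,6,7,8,8a-hexahydronaphthalen-2-yl (2E,4E,6S)-6-methylocta-2,4-dienoate (CNP0215744.1), via mixed anhydride 29 (not isolated)
Conditions: 28, 2,4,6-trichlorobenzoyl chloride, Et3N, THF, rt; then 22, DMAP, toluene, rt
Reagents that add atoms: none
Why: Yamaguchi esterification, in which DMAP attacks the mixed anhydride at the less hindered dienoyl carbonyl and the acylpyridinium acylates the hindered allylic alcohol on oxygen, so C3 keeps its configuration.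

**Compound list**
1 | (R)-5-(hydroxymethyl)furan-2(5H)-one | OC[C@@H]1OC(=O)C=C1 | starting material
2 | (R)-5-{[(tert-butyldimethylsilyl)oxy]methyl}furan-2(5H)-one | CC(C)(C)[Si](C)(C)OC[C@@H]1OC(=O)C=C1 | intermediate
3 | (4R,5R)-5-{[(tert-butyldimethylsilyl)oxy]methyl}-4-methyldihydrofuran-2(3H)-one (4-methyl trans to the C5 side chain) | CC(C)(C)[Si](C)(C)OC[C@@H]1OC(=O)C[C@H]1C | intermediate
4 | lithium enolate of 3 | CC(C)(C)[Si](C)(C)OC[C@@H]1OC(O[Li])=C[C@H]1C | intermediate (not isolated)
5 | (3R,4R,5R)-5-{[(tert-butyldimethylsilyl)oxy]methyl}-3,4-dimethyldihydrofuran-2(3H)-one | CC(C)(C)[Si](C)(C)OC[C@@H]1OC(=O)[C@H](C)[C@H]1C | intermediate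
6 | 5-bromopent-1-ene | C=CCCCBr | starting material
7 | lithium enolate of 5 | CC(C)(C)[Si](C)(C)OC[C@@H]1OC(O[Li])=C(C)[C@H]1C | intermediate (not isolated)
8 | (3R,4R,5R)-5-{[(tert-butyldimethylsilyl)oxy]methyl}-3,4-dimethyl-3-(pent-4-en-1-yl)dihydrofuran-2(3H)-one (pentenyl trans, 3-methyl cis to the 4-methyl) | CC(C)(C)[Si](C)(C)OC[C@@H]1OC(=O)[C@](C)(CCCC=C)[C@H]1C | intermediate
9 | (3R,4R,5R)-5-{[(tert-butyldimethylsilyl)oxy]methyl}-3,4-dimethyl-3-(pent-4-en-1-yl)tetrahydrofuran-2-ol (lactol, both anomers) | CC(C)(C)[Si](C)(C)OC[C@@H]1OC(O)[C@](C)(CCCC=C)[C@H]1C | intermediate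
10 | (2R,3R,4R)-1-[(tert-butyldimethylsilyl)oxy]-4-ethynyl-3,4-dimethylnon-8-en-2-ol | CC(C)(C)[Si](C)(C)OC[C@H](O)[C@H](C)[C@](C)(C#C)CCCC=C | intermediate
11 | (2R,3R,4R)-1,2-bis[(tert-butyldimethylsilyl)oxy]-4-ethynyl-3,4-dimethylnon-8-ene | CC(C)(C)[Si](C)(C)OC[C@H](O[Si](C)(C)C(C)(C)C)[C@H](C)[C@](C)(C#C)CCCC=C | intermediate
12 | (2R,3R,4R)-2-[(tert-butyldimethylsilyl)oxy]-4-ethynyl-3,4-dimethylnon-8-en-1-ol | OC[C@H](O[Si](C)(C)C(C)(C)C)[C@H](C)[C@](C)(C#C)CCCC=C | intermediate
13 | (2R,3R,4R)-2-[(tert-butyldimethylsilyl)oxy]-4-ethynyl-3,4-dimethylnon-8-enal | O=C[C@H](O[Si](C)(C)C(C)(C)C)[C@H](C)[C@](C)(C#C)CCCC=C | intermediate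
14 | (3S,4R,5R)-3-[(tert-butyldimethylsilyl)oxy]-5-ethynyl-4,5-dimethyldeca-1,9-diene | C=C[C@H](O[Si](C)(C)C(C)(C)C)[C@H](C)[C@](C)(C#C)CCCC=C | intermediate
15 | tert-butyl{[(1R,2S,8aR)-1,8a-dimethyl-1,2,6,7,8,8a-hexahydronaphthalen-2-yl]oxy}dimethylsilane | CC(C)(C)[Si](C)(C)O[C@H]1C=CC2=CCCC[C@]2(C)[C@H]1C | intermediate
16 | (4aR,5R,6S)-6-[(tert-butyldimethylsilyl)oxy]-4a,5-dimethyl-4,4a,5,6-tetrahydronaphthalen-2(3H)-one | CC(C)(C)[Si](C)(C)O[C@H]1C=CC2=CC(=O)CC[C@]2(C)[C@H]1C | intermediate
17 | lithium enolate of 16 (C7=C8 cross-conjugated dienolate) | CC(C)(C)[Si](C)(C)O[C@H]1C=CC2=CC(O[Li])=CC[C@]2(C)[C@H]1C | intermediate (not isolated)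
18 | chlorozinc enolate of 16 | CC(C)(C)[Si](C)(C)O[C@H]1C=CC2=CC(O[Zn]Cl)=CC[C@]2(C)[C@H]1C | intermediate (not isolated)
19 | (4aR,5R,6S)-6-[(tert-butyldimethylsilyl)oxy]-3-(2-hydroxypropan-2-yl)-4a,5-dimethyl-4,4a,5,6-tetrahydronaphthalen-2(3H)-one (C3 epimers) | CC(C)(C)[Si](C)(C)O[C@H]1C=CC2=CC(=O)C(C(C)(C)O)C[C@]2(C)[C@H]1C | intermediate
20 | methanesulfonate of the tertiary alcohol of 19 | CC(C)(C)[Si](C)(C)O[C@H]1C=CC2=CC(=O)C(C(C)(C)OS(C)(=O)=O)C[C@]2(C)[C@H]1C | intermediate (not isolated)
21 | (4aR,5R,6S)-6-[(tert-butyldimethylsilyl)oxy]-4a,5-dimethyl-3-(propan-2-ylidene)-4,4a,5,6-tetrahydronaphthalen-2(3H)-one | CC(C)(C)[Si](C)(C)O[C@H]1C=CC2=CC(=O)C(=C(C)C)C[C@]2(C)[C@H]1C | intermediate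
22 | (4aR,5R,6S)-6-hydroxy-4a,5-dimethyl-3-(propan-2-ylidene)-4,4a,5,6-tetrahydronaphthalen-2(3H)-one | O[C@H]1C=CC2=CC(=O)C(=C(C)C)C[C@]2(C)[C@H]1C | intermediate
23 | (S)-2-methylbutan-1-ol | CC[C@H](C)CO | starting material
24 | (S)-2-methylbutanal | CC[C@H](C)C=O | intermediate
25 | triethyl 4-phosphonocrotonate, ethyl (E)-4-(diethoxyphosphoryl)but-2-enoate | CCOC(=O)/C=C/CP(=O)(OCC)OCC | starting material
26 | lithium salt of the γ-carbanion of 25 | [Li+].CCOC(=O)/C=C/[CH-]P(=O)(OCC)OCC | intermediate (not isolated)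
27 | ethyl (2E,4E,6S)-6-methylocta-2,4-dienoate | CC[C@H](C)/C=C/C=C/C(=O)OCC | intermediate
28 | (2E,4E,6S)-6-methylocta-2,4-dienoic acid | CC[C@H](C)/C=C/C=C/C(=O)O | intermediate
29 | (2E,4E,6S)-6-methylocta-2,4-dienoic 2,4,6-trichlorobenzoic anhydride | CC[C@H](C)/C=C/C=C/C(=O)OC(=O)c1c(Cl)cc(Cl)cc1Cl | intermediate (not isolated)
30 | (1R,2S,8aR)-1,8a-dimethyl-6-oxo-7-(propan-2-ylidene)-1,2,6,7,8,8a-hexahydronaphthalen-2-yl (2E,4E,6S)-6-methylocta-2,4-dienoate | CC[C@H](C)/C=C/C=C/C(=O)O[C@H]1C=CC2=CC(=O)C(=C(C)C)C[C@]2(C)[C@H]1C | target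

**Count and risks**
Total step count: 19. Longest linear sequence: 16 (steps 1–15 and step 19); steps 16–18 make the side-chain acid.

Most likely to fail:

1. Step 11. Ruthenium may load on the wrong alkene, or the cascade may stall after the first closure because the vinylcarbene must engage a hindered alkene next to the silyl ether; the result would be cyclopentene-type by-products, oligomers, or catalyst death at the neopentyl-type alkyne. The fallback separates the two closures so that no second alkene is present during the enyne step. It sets out from 11, which has only the pentenyl alkene. Enyne ring-closing metathesis of 11 with second-generation Grubbs catalyst (H2IMes)(PCy3)Cl2Ru=CHPh under ethylene (1 atm) should give (2R,3R)-1,2-bis[(tert-butyldimethylsilyl)oxy]-3-[(1R)-2-ethenyl-1-methylcyclohex-2-en-1-yl]butane F1. HF·pyridine then frees the primary alcohol (2R,3R)-2-[(tert-butyldimethylsilyl)oxy]-3-[(1R)-2-ethenyl-1-methylcyclohex-2-en-1-yl]butan-1-ol F2. Dess–Martin oxidation gives the aldehyde (2R,3R)-2-[(tert-butyldimethylsilyl)oxy]-3-[(1R)-2-ethenyl-1-methylcyclohex-2-en-1-yl]butanal F3, and Wittig methylenation gives the triene tert-butyl{[(3S,4R)-4-[(1R)-2-ethenyl-1-methylcyclohex-2-en-1-yl]pent-1-en-3-yl]oxy}dimethylsilane F4. Ring-closing metathesis of F4 with second-generation Hoveyda–Grubbs catalyst (H2IMes)Cl2Ru=CH(2-i-PrOC6H4) in hot toluene closes ring A and comes back to the route at 15.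

2. Step 12. Hydrogen abstraction may not discriminate between C8–H and the oxygen-bearing C3–H, and the electron-rich diene may be degraded by hexavalent chromium. The fallback replaces the direct C–H to C=O oxidation by an ene-type hydroxylation followed by alcohol oxidation. It sets out from 15: SeO2 (cat.) and t-BuOOH in CH2Cl2 should give the allylic alcohol (4aR,5R,6S)-6-[(tert-butyldimethylsilyl)oxy]-4a,5-dimethyl-2,3,4,4a,5,6-hexahydronaphthalen-2-ol F5 as a mixture of carbinol epimers. Oxidation of F5 with MnO2 comes back to the route at 16.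

3. Step 4. Facial selectivity at the quaternary center may be insufficient or inverted, because the C4 methyl group directs the electrophile to the face that the C5 silyloxymethyl group shields; in addition, SN2 of an unactivated bromide at a tetrasubstituted enolate is slow. The fallback reverses the order of the two alkylations, which gives the opposite C5 configuration for a given facial bias and so turns an unwanted preference into the wanted one. It sets out from 3: enolate 4 is alkylated with 6 to give (3R,4R,5R)-5-{[(tert-butyldimethylsilyl)oxy]methyl}-4-methyl-3-(pent-4-en-1-yl)dihydrofuran-2(3H)-one F6. Deprotonation with LiN(i-Pr)2 gives the lithium enolate of the pentenyl lactone F7, and methylation with iodomethane (now the incoming group, anti to the C5 side chain) comes back to the route at 8, with epimers separated by chromatography.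

Further compounds
F1 | step 11 | (2R,3R)-1,2-bis[(tert-butyldimethylsilyl)oxy]-3-[(1R)-2-ethenyl-1-methylcyclohex-2-en-1-yl]butane | CC(C)(C)[Si](C)(C)OC[C@H](O[Si](C)(C)C(C)(C)C)[C@H](C)[C@@]1(C)CCCC=C1C=C
F2 | step 11 | (2R,3R)-2-[(tert-butyldimethylsilyl)oxy]-3-[(1R)-2-ethenyl-1-methylcyclohex-2-en-1-yl]butan-1-ol | OC[C@H](O[Si](C)(C)C(C)(C)C)[C@H](C)[C@@]1(C)CCCC=C1C=C
F3 | step 11 | (2R,3R)-2-[(tert-butyldimethylsilyl)oxy]-3-[(1R)-2-ethenyl-1-methylcyclohex-2-en-1-yl]butanal | O=C[C@H](O[Si](C)(C)C(C)(C)C)[C@H](C)[C@@]1(C)CCCC=C1C=C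
F4 | step 11 | tert-butyl{[(3S,4R)-4-[(1R)-2-ethenyl-1-methylcyclohex-2-en-1-yl]pent-1-en-3-yl]oxy}dimethylsilane | C=C[C@H](O[Si](C)(C)C(C)(C)C)[C@H](C)[C@@]1(C)CCCC=C1C=C
F5 | step 12 | (4aR,5R,6S)-6-[(tert-butyldimethylsilyl)oxy]-4a,5-dimethyl-2,3,4,4a,5,6-hexahydronaphthalen-2-ol (C2 epimers) | CC(C)(C)[Si](C)(C)O[C@H]1C=CC2=CC(O)CC[C@]2(C)[C@H]1C
F6 | step 4 | (3R,4R,5R)-5-{[(tert-butyldimethylsilyl)oxy]methyl}-4-methyl-3-(pent-4-en-1-yl)dihydrofuran-2(3H)-one | CC(C)(C)[Si](C)(C)OC[C@@H]1OC(=O)[C@H](CCCC=C)[C@H]1C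
F7 | step 4 | lithium enolate of F6 | CC(C)(C)[Si](C)(C)OC[C@@H]1OC(O[Li])=C(CCCC=C)[C@H]1C
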